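## Retrosynthetic overview
1. The Z-coumarate comes from the E-coumarate by sensitised E-to-Z isomerisation in the last step. This sets the only stereo-element not inherited from the starting material.
2. The key disconnection is the ester bond C19–O–C(=O), giving ent-labda-8(17),13(16),14-trien-19-ol and (E)-4-acetoxycinnamic acid.
3. The myrcene-type diene comes from the α-alkylbutenolide of andrograpanin, with both lactone oxygens removed in one flask.
4. Andrograpanin comes from andrographolide by two deoxygenations. C14 goes through a traceless C14–N bond (allylic diazene). C3 goes through a 3,19-cyclic thionocarbonate that frees only O19.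
5. Ring order: no carbocycle is built, because rings A and B with C4, C5, C9 and C10 come intact from andrographolide. A temporary 1,3-dioxane-2-thione ring is closed in step 2 and cleaved in step 3, and the butenolide ring is opened in step 4.

Assumption: labdane numbering is used (C19 is the axial CH2O on C4, cis to C20). The SMILES is read as the ent-labdane (4R,5S,9R,10S) carrying a Z-coumarate, which is the same absolute series and C4 configuration as andrographolide.

## Route

Step 1
Reactants: 1 andrographolide
Product: 4 14-deoxyandrographolide, via N-sulfonylhydrazine adduct 2 (not isolated), via allylic diazene 3 (not isolated)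
Conditions: 2-nitrobenzenesulfonohydrazide (NBSH, 2.2 equiv), PPh3 (2.2 equiv), DEAD (2.2 equiv), THF–N-methylmorpholine, −30 °C, 2 h, then 23 °C, 3 h
Reagents that add atoms: none
Why: Myers reductive allylic transposition: the Mitsunobu reaction forms the C14–N bond by SN2 only at the allylic secondary 14-OH (the neopentylic 19-OH and hindered 3-OH cannot be displaced and return on work-up), warming expels the sulfinic acid to give the allylic diazene, and retro-ene loss of N2 delivers H to C12 and moves the alkene to C13=C14, so the C14 stereocentre disappears while C3, C4, C5, C9 and C10 are untouched.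

Step 2
Reactants: 4 14-deoxyandrographolide
Product: 5 14-deoxyandrographolide 3,19-cyclic thionocarbonate
Conditions: 1,1'-thiocarbonyldiimidazole (1.5 equiv), DMAP (0.1 equiv), THF, 65 °C
Reagents that add atoms: 1,1'-thiocarbonyldiimidazole, S=C(n1ccnc1)n1ccnc1
Why: Cyclic thionocarbonate formation: the only two hydroxyls left are 1,3-related (equatorial O3, axial C19–O), so thioacyl transfer to the primary O19 is followed by six-ring closure on O3 with loss of the second imidazole, and no stereocentre is touched.

Step 3
Reactants: 5 14-deoxyandrographolide 3,19-cyclic thionocarbonate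
Product: 7 andrograpanin, via S-stannyl thiocarbonate 6 (not isolated)
Conditions: Bu3SnH (2 equiv, slow addition), AIBN (0.2 equiv), toluene, 100 °C; then H2O, SiO2, rt
Reagents that add atoms: none
Why: Barton–McCombie deoxygenation in its cyclic thionocarbonate form: the Bu3Sn radical adds to sulfur, the dioxanyl radical fragments at C3–O (secondary radical) rather than C19–O (primary neopentylic radical), the C3 radical takes H from Bu3SnH, and hydrolysis of the S-stannyl thiocarbonate with loss of COS frees only 19-OH, so C3 becomes CH2 and C4 keeps its configuration.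

Step 4
Reactants: 7 andrograpanin
Product: 9 ent-labda-8(17),13(16),14-trien-19-ol, via ene-triol 8 (not isolated)
Conditions: LiAlH4 (1.0 equiv), THF, 0 °C, 1 h; solution cannulated into the black slurry from TiCl3 (8 equiv) and LiAlH4 (3.5 equiv), THF, 0 °C to reflux, 2 h; aq K2CO3
Reagents that add atoms: none
Why: Proposed new method: a one-flask reductive unmasking of an α-alkylbutenolide as a 2-alkyl-1,3-butadiene, in which LiAlH4 opens the lactone by 1,2-reduction to the (Z)-2-ene-1,4-diolate (the ring fixes Z), the aluminium alkoxides pass to low-valent titanium by salt metathesis with the titanium chlorides, one weak allylic C–O bond breaks homolytically, and the allyl-titanium species expels the second allylic oxygen in a 1,4-elimination driven by Ti–O bond strength to create C13=C16 and C14=C15, while the non-allylic C19–O bond stays a spectator alkoxide and TiCl3:LiAlH4 is held near 2:1 overall so no free hydride remains to hydroaluminate the new vinyl group; the closest known reaction types are the LiAlH4 reduction of butenolides to (Z)-enediols and the titanium-induced (McMurry-type) reductive elimination of isolated 2-ene-1,4-diols, which have not been merged or applied to a lactone; no stereocentre is formed or touched.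

Step 5
Reactants: 9 ent-labda-8(17),13(16),14-trien-19-ol; 10 (E)-4-acetoxycinnamic acid
Product: 12 ent-labda-8(17),13(16),14-trien-19-yl (E)-4-hydroxycinnamate, via acetoxycinnamate ester 11 (not isolated)
Conditions: 10 (1.5 equiv), N,N'-diisopropylcarbodiimide (DIC, 1.6 equiv), DMAP (0.3 equiv), CH2Cl2, 0 °C to rt; then MeOH, K2CO3 (0.1 equiv), 0 °C, 30 min
Reagents that add atoms: none
Why: Steglich esterification makes the fragment-joining C19–O–acyl bond (19-OH is the only hydroxyl and is primary, and the E-enoate cannot be damaged by DMAP), and the aryl acetate, far more electrophilic than the neopentylic cinnamate, is then removed in the same flask by K2CO3-catalysed transesterification to methanol, with no stereocentre involved.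

Step 6
Reactants: 12 ent-labda-8(17),13(16),14-trien-19-yl (E)-4-hydroxycinnamate
Product: 13 ent-labda-8(17),13(16),14-trien-19-yl (Z)-4-hydroxycinnamate
Conditions: fac-Ir(ppy)3 (1 mol %), argon-sparged MeCN (5 mM), 450 nm LED, 25 °C, 12 h; residual 12 separated on silica in the dark and resubmitted
Reagents that add atoms: none
Why: Triplet energy-transfer (sensitised) E-to-Z isomerisation of a cinnamate: the planar E-coumarate accepts the triplet energy of the iridium sensitiser and relaxes through a twisted triplet, the deconjugated Z-isomer is a poorer acceptor and accumulates, the isolated C8(17) alkene is out of energetic reach, and the 2-alkylbutadiene (higher triplet energy, both termini CH2) can only decay unchanged, so the Z geometry is set while C4, C5, C9 and C10 stay as they are.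

## Compound list
1 | andrographolide, (3R,4R,5S,9R,10S,12E,14S)-3,14,19-trihydroxy-ent-labda-8(17),12-dien-16,15-olide | O=C1OC[C@@H](O)/C1=C\C[C@@H]2C(=C)CC[C@@H]3[C@](C)(CO)[C@H](O)CC[C@@]23C | starting material
2 | (14R)-14-deoxy-14-[1-(2-nitrophenylsulfonyl)hydrazinyl]andrographolide (Mitsunobu adduct, inverted at C14) | O=C1OC[C@H](N(N)S(=O)(=O)c4ccccc4[N+](=O)[O-])/C1=C\C[C@@H]2C(=C)CC[C@@H]3[C@](C)(CO)[C@H](O)CC[C@@]23C | intermediate
3 | (14R)-14-deoxy-14-diazenylandrographolide (allylic monoalkyl diazene) | O=C1OC[C@H](N=N)/C1=C\C[C@@H]2C(=C)CC[C@@H]3[C@](C)(CO)[C@H](O)CC[C@@]23C | intermediate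
4 | 14-deoxyandrographolide, (3R,4R,5S,9R,10S)-3,19-dihydroxy-ent-labda-8(17),13-dien-16,15-olide | O=C1OCC=C1CC[C@@H]2C(=C)CC[C@@H]3[C@](C)(CO)[C@H](O)CC[C@@]23C | intermediate
5 | 14-deoxyandrographolide 3,19-cyclic thionocarbonate (1,3-dioxane-2-thione fused on C3–C4, core configuration as in 4) | O=C1OCC=C1CC[C@@H]2C(=C)CC[C@@H]3[C@]4(C)COC(=S)O[C@@H]4CC[C@@]23C | intermediate
6 | andrograpanin 19-O-[(tributylstannylsulfanyl)carbonyl] derivative | O=C1OCC=C1CC[C@@H]2C(=C)CC[C@@H]3[C@](C)(COC(=O)S[Sn](CCCC)(CCCC)CCCC)CCC[C@@]23C | intermediate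
7 | andrograpanin, (4R,5S,9R,10S)-19-hydroxy-ent-labda-8(17),13-dien-16,15-olide | O=C1OCC=C1CC[C@@H]2C(=C)CC[C@@H]3[C@](C)(CO)CCC[C@@]23C | intermediate
8 | (4R,5S,9R,10S,13Z)-ent-labda-8(17),13-diene-15,16,19-triol | OC/C=C(\CO)CC[C@@H]1C(=C)CC[C@@H]2[C@](C)(CO)CCC[C@@]12C | intermediate
9 | (4R,5S,9R,10S)-ent-labda-8(17),13(16),14-trien-19-ol | C=CC(=C)CC[C@@H]1C(=C)CC[C@@H]2[C@](C)(CO)CCC[C@@]12C | intermediate
10 | (E)-4-acetoxycinnamic acid | CC(=O)Oc1ccc(/C=C/C(=O)O)cc1 | starting material
11 | (4R,5S,9R,10S)-ent-labda-8(17),13(16),14-trien-19-yl (E)-4-acetoxycinnamate | C=CC(=C)CC[C@@H]1C(=C)CC[C@@H]2[C@](C)(COC(=O)/C=C/c3ccc(OC(C)=O)cc3)CCC[C@@]12C | intermediate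
12 | (4R,5S,9R,10S)-ent-labda-8(17),13(16),14-trien-19-yl (E)-4-hydroxycinnamate | C=CC(=C)CC[C@@H]1C(=C)CC[C@@H]2[C@](C)(COC(=O)/C=C/c3ccc(O)cc3)CCC[C@@]12C | intermediate
13 | (4R,5S,9R,10S)-ent-labda-8(17),13(16),14-trien-19-yl (Z)-4-hydroxycinnamate, CNP0131099.2 | C=CC(=C)CC[C@@H]1C(=C)CC[C@@H]2[C@](C)(COC(=O)/C=C\c3ccc(O)cc3)CCC[C@@]12C | target

## Step count and weak points
Total step count: 6. Longest linear sequence: 6 (1 to 13).

**Step 1.**
- Risks:
  - The activated 14-OH may undergo 1,4-elimination to the 11,12-didehydro compound.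
  - The hydrazide may attack C12 in an SN2' sense, which after retro-ene gives the alkylidene-lactone isomer.
  - The 3,19-diol ties up phosphonium reagent.
  - Surplus NBSH can give diimide.
- The fallback sets out from 1 and comes back at 4, replacing the C–N route by a hydride SN2' route.
- 1 is peracetylated (Ac2O, pyridine, DMAP, rt) to 3,14,19-tri-O-acetylandrographolide F1.
- NaBH4 in THF–MeOH at 0 °C adds hydride to C12 of the alkylidene lactone and the enolate expels the 14-acetate (conjugate reduction, then E1cB). This gives 3,19-di-O-acetyl-14-deoxyandrographolide F2.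
- K2CO3 in MeOH removes both acetates to give 4.

**Step 4 (the proposed new step).**
- Risks:
  - Some 1,4-hydride addition to the butenolide.
  - Sluggish transfer of the alkoxides from aluminium to titanium.
  - Dimerisation of the allyl radical.
  - Hydroalumination of the diene if hydride is in excess.
- The fallback uses known chemistry, sets out from 7 and comes back at 9.
- iBu2AlH (CH2Cl2, −78 to 0 °C) gives triol 8, which is isolated.
- Corey–Kim allylic chlorination (N-chlorosuccinimide, Me2S, CH2Cl2, −20 °C) converts only the two allylic hydroxyls and leaves 19-OH free. This gives (13Z)-15,16-dichloro-ent-labda-8(17),13-dien-19-ol F3.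
- Zn dust in EtOH at rt effects the classical reductive 1,4-elimination of the 1,4-dichloro-2-ene to 9.

**Step 6.**
- Risks:
  - The diene in the same molecule is a triplet quencher and may slow the reaction or enter [2+2] chemistry.
  - The photostationary state may not be rich enough in Z on precious material.
- The fallback sets out from 9 and 10 and comes back at 13. It sets the geometry on the diene-free acid before the C–O bond is made.
- 10 is irradiated (fac-Ir(ppy)3, MeCN, 450 nm) and separated from remaining 10 to give (Z)-4-acetoxycinnamic acid F4.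
- F4 is coupled with 9 by the Shiina method (2-methyl-6-nitrobenzoic anhydride, Et3N, DMAP 0.1 equiv, CH2Cl2, 0 °C). This gives ent-labda-8(17),13(16),14-trien-19-yl (Z)-4-acetoxycinnamate F5.
- Pyrrolidine (1.2 equiv, CH2Cl2, 0 °C, dark) removes the aryl acetate by aminolysis to give 13.

## Further compounds
F1 | step 1 | 3,14,19-tri-O-acetylandrographolide | O=C1OC[C@@H](OC(C)=O)/C1=C\C[C@@H]2C(=C)CC[C@@H]3[C@](C)(COC(C)=O)[C@H](OC(C)=O)CC[C@@]23C
F2 | step 1 | 3,19-di-O-acetyl-14-deoxyandrographolide | O=C1OCC=C1CC[C@@H]2C(=C)CC[C@@H]3[C@](C)(COC(C)=O)[C@H](OC(C)=O)CC[C@@]23C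
F3 | step 4 | (13Z)-15,16-dichloro-ent-labda-8(17),13-dien-19-ol | ClC/C=C(\CCl)CC[C@@H]1C(=C)CC[C@@H]2[C@](C)(CO)CCC[C@@]12C
F4 | step 6 | (Z)-4-acetoxycinnamic acid | CC(=O)Oc1ccc(/C=C\C(=O)O)cc1
F5 | step 6 | ent-labda-8(17),13(16),14-trien-19-yl (Z)-4-acetoxycinnamate | C=CC(=C)CC[C@@H]1C(=C)CC[C@@H]2[C@](C)(COC(=O)/C=C\c3ccc(OC(C)=O)cc3)CCC[C@@]12C
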